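**Retrosynthetic overview**

- Locants: C1 (aryl, endo), O2, C3, C3a (OH), C4 (aryl, exo), O5, C6, C6a (H). Ring A is C3a/C4/O5/C6/C6a and ring B is C1/O2/C3/C3a/C6a.
- Last operations: O-debenzylation, and before it a hydroxyl-directed syn hydrogenation of a C1=C6a enol ether, which places H-1 and H-6a on the face of the 3a-OH and so makes the C1 aryl endo.
- Key disconnection: the C3a–C6a and O2–C1 bonds are formed together in a silyl-cation-catalysed (3+2) cycloisomerisation of an acyclic 1-silyloxy-2-ketone carrying a 3-arylpropargyl ether; ring A closes first (C–C), ring B directly after (C–O), in the same operation.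
- Enabling feature: in ring B, O2–C3–C3a(O) is a 1-oxy-2-ketone unit (nucleophilic O2, electrophilic C3a, one CH2 apart) facing the C6a–C1 pair, and C1 carries a 4-oxygenated aryl group that can hold positive charge, so C6a≡C1 can be an aryl alkyne.
- The precursor's only stereocentre (later C4) comes from an iridium-catalysed asymmetric allylic etherification joining a cinnamyl carbonate and an arylpropargyl alcohol; the vinyl group is then turned into the 1-silyloxy-2-ketone.

Key step: step 9

Remark: the (Sa,Sc,Sc) phosphoramidite in step 5 is assumed to give the (S)-ether; if the sense of induction is the opposite, the (Ra,Rc,Rc) ligand is used.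

**Route**

Step 1
Reactants: 1 4-(benzyloxy)-3-methoxybenzaldehyde; 2 triethyl phosphonoacetate
Product: 3 ethyl (2E)-3-[4-(benzyloxy)-3-methoxyphenyl]prop-2-enoate
Conditions: NaH, THF, 0 °C to rt
Reagents that add atoms: none
Why: Horner–Wadsworth–Emmons olefination of an aryl aldehyde with a stabilised phosphonate anion should give the (E)-cinnamate.

Step 2
Reactants: 3 ethyl (2E)-3-[4-(benzyloxy)-3-methoxyphenyl]prop-2-enoate
Product: 4 (2E)-3-[4-(benzyloxy)-3-methoxyphenyl]prop-2-en-1-ol
Conditions: iBu2AlH (2.2 equiv), CH2Cl2, −78 °C; aqueous potassium sodium tartrate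
Reagents that add atoms: none
Why: 1,2-reduction of a conjugated ester by an aluminium hydride should give the allylic alcohol and leave the alkene untouched.

Step 3
Reactants: 4 (2E)-3-[4-(benzyloxy)-3-methoxyphenyl]prop-2-en-1-ol
Product: 5 (2E)-3-[4-(benzyloxy)-3-methoxyphenyl]prop-2-en-1-yl methyl carbonate
Conditions: ClCO2Me, pyridine, CH2Cl2, 0 °C
Reagents that add atoms: methyl chloroformate, COC(=O)Cl
Why: O-acylation with a chloroformate installs the carbonate leaving group needed for allyliridium formation.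

Step 4
Reactants: 6 1-(benzyloxy)-4-bromo-2-methoxybenzene; 7 prop-2-yn-1-ol
Product: 8 3-[4-(benzyloxy)-3-methoxyphenyl]prop-2-yn-1-ol
Conditions: Pd(PPh3)2Cl2 (3 mol%), CuI (5 mol%), Et3N, THF, 65 °C
Reagents that add atoms: none
Why: Sonogashira coupling of an aryl bromide with a terminal alkyne tolerates the free alcohol.

Step 5
Reactants: 5 (2E)-3-[4-(benzyloxy)-3-methoxyphenyl]prop-2-en-1-yl methyl carbonate; 8 3-[4-(benzyloxy)-3-methoxyphenyl]prop-2-yn-1-ol
Product: 9 1-(benzyloxy)-4-[(1S)-1-({3-[4-(benzyloxy)-3-methoxyphenyl]prop-2-yn-1-yl}oxy)prop-2-en-1-yl]-2-methoxybenzene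
Conditions: [Ir(cod)Cl]2 (2 mol%), (Sa,Sc,Sc)-(1,1′-binaphthalene-2,2′-diyl) N,N-bis(1-phenylethyl)phosphoramidite (4 mol%), K3PO4 (0.5 equiv), THF, rt
Reagents that add atoms: none
Why: Iridium-catalysed asymmetric allylic etherification (Hartwig type) of a linear cinnamyl carbonate with a primary alcohol should attack the aryl-bearing allyl terminus, giving the branched ether; the phosphoramidite ligand sets the benzylic stereocentre (S here, the later C4).

Step 6
Reactants: 9 1-(benzyloxy)-4-[(1S)-1-({3-[4-(benzyloxy)-3-methoxyphenyl]prop-2-yn-1-yl}oxy)prop-2-en-1-yl]-2-methoxybenzene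
Product: 10 (3R)-3-[4-(benzyloxy)-3-methoxyphenyl]-3-({3-[4-(benzyloxy)-3-methoxyphenyl]prop-2-yn-1-yl}oxy)propane-1,2-diol (both C2 epimers)
Conditions: OsO4 (2 mol%), N-methylmorpholine N-oxide, acetone/H2O, 0 °C to rt
Reagents that add atoms: N-methylmorpholine N-oxide, C[N+]1([O-])CCOCC1; water, O
Why: Upjohn dihydroxylation should take the terminal alkene much faster than the internal aryl alkyne; the new carbinol centre is oxidised away in step 8, so both epimers are carried on.

Step 7
Reactants: 10 (3R)-3-[4-(benzyloxy)-3-methoxyphenyl]-3-({3-[4-(benzyloxy)-3-methoxyphenyl]prop-2-yn-1-yl}oxy)propane-1,2-diol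
Product: 11 (3R)-3-[4-(benzyloxy)-3-methoxyphenyl]-3-({3-[4-(benzyloxy)-3-methoxyphenyl]prop-2-yn-1-yl}oxy)-1-[(triethylsilyl)oxy]propan-2-ol (both C2 epimers)
Conditions: Et3SiCl (1.05 equiv), imidazole, CH2Cl2, −40 °C
Reagents that add atoms: chlorotriethylsilane, CC[Si](Cl)(CC)CC
Why: Selective silylation of the primary hydroxyl of a 1,2-diol at low temperature; this silyl group is the one that is shuttled in step 9.

Step 8
Reactants: 11 (3R)-3-[4-(benzyloxy)-3-methoxyphenyl]-3-({3-[4-(benzyloxy)-3-methoxyphenyl]prop-2-yn-1-yl}oxy)-1-[(triethylsilyl)oxy]propan-2-ol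
Product: 12 (1R)-1-[4-(benzyloxy)-3-methoxyphenyl]-1-({3-[4-(benzyloxy)-3-methoxyphenyl]prop-2-yn-1-yl}oxy)-3-[(triethylsilyl)oxy]propan-2-one
Conditions: Dess–Martin periodinane, CH2Cl2, 0 °C to rt
Reagents that add atoms: none
Why: Dess–Martin oxidation of the secondary alcohol under non-basic conditions should give the α-alkoxy ketone without epimerising the benzylic stereocentre.

Step 9
Reactants: 12 (1R)-1-[4-(benzyloxy)-3-methoxyphenyl]-1-({3-[4-(benzyloxy)-3-methoxyphenyl]prop-2-yn-1-yl}oxy)-3-[(triethylsilyl)oxy]propan-2-one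
Product: 13 (3aS,4R)-1,4-bis[4-(benzyloxy)-3-methoxyphenyl]-3a-[(triethylsilyl)oxy]-3a,4-dihydro-3H,6H-furo[3,4-c]furan (C1=C6a enol ether; 4-aryl cis to the 3a-silyloxy group)
Conditions: Et3SiOTf (10 mol%), 2,6-di-tert-butyl-4-methylpyridine (15 mol%), CH2Cl2, −78 to −40 °C; Et3N quench
Reagents that add atoms: none
Why: Proposed new method: Et3Si+ silylates the ketone oxygen to a siloxycarbenium ion, the alkyne carbon remote from the aryl group attacks it (5-exo-dig, closes ring A, forms C3a–C6a), and the linear 4-alkoxyaryl-stabilised vinyl cation at C1 is captured in its own plane by the silyl ether oxygen (5-endo-dig-type closure of ring B, forms O2–C1), after which the oxonium ion passes Et3Si+ to the next ketone, so the step is a silyl-cation chain isomerisation. The closest known reaction types are the alkyne Prins cyclisation and the Lewis acid carbonyl–alkyne metathesis, which share the first two events, and the Noyori-type capture of oxocarbenium ions by silyl ethers with release of R3Si+. The only new stereocentre, C3a, is set by the existing C4 centre: in the closing conformer the C4–O bond lies in the forming ring, the silyl group of the carbenium ion sits on the CH2 side, the C4–H bond eclipses the C3a–CH2OSi bond and the aryl group lies beside the carbenium oxygen (least A(1,2) strain), so aryl and OSiEt3 should end up cis (aryl exo). The step needs exo attack at the alkyne (secured by the cation-stabilising aryl on the other alkyne carbon), O-capture in place of oxetene formation (five- against four-membered ring; arene capture would need a bridgehead alkene) and survival of the acid-labile 3-silyloxy enol ether (tertiary O–Si in place of O–H, hindered base, low temperature, amine quench).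

Step 10
Reactants: 13 (3aS,4R)-1,4-bis[4-(benzyloxy)-3-methoxyphenyl]-3a-[(triethylsilyl)oxy]-3a,4-dihydro-3H,6H-furo[3,4-c]furan
Product: 14 (3aS,4R)-1,4-bis[4-(benzyloxy)-3-methoxyphenyl]-3a,4-dihydro-3H,6H-furo[3,4-c]furan-3a-ol
Conditions: Bu4NF, THF, 0 °C
Reagents that add atoms: none
Why: Fluoride cleavage of the tertiary silyl ether is basic, which the acid-labile enol ether tolerates, and touches no stereocentre.

Step 11
Reactants: 14 (3aS,4R)-1,4-bis[4-(benzyloxy)-3-methoxyphenyl]-3a,4-dihydro-3H,6H-furo[3,4-c]furan-3a-ol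
Product: 15 (1R,3aS,4R,6aR)-1,4-bis[4-(benzyloxy)-3-methoxyphenyl]tetrahydro-1H,3H-furo[3,4-c]furan-3a(4H)-ol (1-aryl endo, 4-aryl exo)
Conditions: [Ir(cod)(PCy3)(py)]PF6 (5 mol%), H2 (1 atm), CH2Cl2, 0 °C to rt
Reagents that add atoms: none
Why: Hydroxyl-directed homogeneous hydrogenation: the tertiary 3a-OH binds the cationic iridium centre and both hydrogens should be delivered to the C1=C6a enol ether from the OH face, giving the cis ring fusion (H-6a cis to 3a-OH) and H-1 cis to H-6a, which is the endo aryl at C1.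

Step 12
Reactants: 15 (1R,3aS,4R,6aR)-1,4-bis[4-(benzyloxy)-3-methoxyphenyl]tetrahydro-1H,3H-furo[3,4-c]furan-3a(4H)-ol
Product: 16 (1R,3aS,4R,6aR)-1,4-bis(4-hydroxy-3-methoxyphenyl)tetrahydro-1H,3H-furo[3,4-c]furan-3a(4H)-ol
Conditions: H2 (1 atm), Pd/C (10%), EtOAc/EtOH, rt, short reaction time
Reagents that add atoms: none
Why: Hydrogenolysis of the two aryl benzyl ethers under neutral conditions, stopped early so that the benzylic ring C–O bonds of the furofuran are kept.

**Compound list**

1 | 4-(benzyloxy)-3-methoxybenzaldehyde | COc1cc(C=O)ccc1OCc1ccccc1 | starting material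
2 | triethyl phosphonoacetate | CCOC(=O)CP(=O)(OCC)OCC | starting material
3 | ethyl (2E)-3-[4-(benzyloxy)-3-methoxyphenyl]prop-2-enoate | CCOC(=O)/C=C/c1ccc(OCc2ccccc2)c(OC)c1 | intermediate
4 | (2E)-3-[4-(benzyloxy)-3-methoxyphenyl]prop-2-en-1-ol | OC/C=C/c1ccc(OCc2ccccc2)c(OC)c1 | intermediate
5 | (2E)-3-[4-(benzyloxy)-3-methoxyphenyl]prop-2-en-1-yl methyl carbonate | COC(=O)OC/C=C/c1ccc(OCc2ccccc2)c(OC)c1 | intermediate
6 | 1-(benzyloxy)-4-bromo-2-methoxybenzene | COc1cc(Br)ccc1OCc1ccccc1 | starting material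
7 | prop-2-yn-1-ol | C#CCO | starting material
8 | 3-[4-(benzyloxy)-3-methoxyphenyl]prop-2-yn-1-ol | OCC#Cc1ccc(OCc2ccccc2)c(OC)c1 | intermediate
9 | 1-(benzyloxy)-4-[(1S)-1-({3-[4-(benzyloxy)-3-methoxyphenyl]prop-2-yn-1-yl}oxy)prop-2-en-1-yl]-2-methoxybenzene | COc1cc([C@@H](OCC#Cc2ccc(OCc3ccccc3)c(OC)c2)C=C)ccc1OCc1ccccc1 | intermediate
10 | (3R)-3-[4-(benzyloxy)-3-methoxyphenyl]-3-({3-[4-(benzyloxy)-3-methoxyphenyl]prop-2-yn-1-yl}oxy)propane-1,2-diol, both C2 epimers | COc1cc([C@@H](OCC#Cc2ccc(OCc3ccccc3)c(OC)c2)C(O)CO)ccc1OCc1ccccc1 | intermediate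
11 | (3R)-3-[4-(benzyloxy)-3-methoxyphenyl]-3-({3-[4-(benzyloxy)-3-methoxyphenyl]prop-2-yn-1-yl}oxy)-1-[(triethylsilyl)oxy]propan-2-ol, both C2 epimers | COc1cc([C@@H](OCC#Cc2ccc(OCc3ccccc3)c(OC)c2)C(O)CO[Si](CC)(CC)CC)ccc1OCc1ccccc1 | intermediate
12 | (1R)-1-[4-(benzyloxy)-3-methoxyphenyl]-1-({3-[4-(benzyloxy)-3-methoxyphenyl]prop-2-yn-1-yl}oxy)-3-[(triethylsilyl)oxy]propan-2-one | COc1cc([C@@H](OCC#Cc2ccc(OCc3ccccc3)c(OC)c2)C(=O)CO[Si](CC)(CC)CC)ccc1OCc1ccccc1 | intermediate
13 | (3aS,4R)-1,4-bis[4-(benzyloxy)-3-methoxyphenyl]-3a-[(triethylsilyl)oxy]-3a,4-dihydro-3H,6H-furo[3,4-c]furan | COc1cc([C@H]2OCC3=C(c4ccc(OCc5ccccc5)c(OC)c4)OC[C@]23O[Si](CC)(CC)CC)ccc1OCc1ccccc1 | intermediate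
14 | (3aS,4R)-1,4-bis[4-(benzyloxy)-3-methoxyphenyl]-3a,4-dihydro-3H,6H-furo[3,4-c]furan-3a-ol | COc1cc([C@H]2OCC3=C(c4ccc(OCc5ccccc5)c(OC)c4)OC[C@]23O)ccc1OCc1ccccc1 | intermediate
15 | (1R,3aS,4R,6aR)-1,4-bis[4-(benzyloxy)-3-methoxyphenyl]tetrahydro-1H,3H-furo[3,4-c]furan-3a(4H)-ol | COc1cc([C@H]2OC[C@@H]3[C@H](c4ccc(OCc5ccccc5)c(OC)c4)OC[C@]23O)ccc1OCc1ccccc1 | intermediate
16 | (1R,3aS,4R,6aR)-1,4-bis(4-hydroxy-3-methoxyphenyl)tetrahydro-1H,3H-furo[3,4-c]furan-3a(4H)-ol | COc1cc([C@H]2OC[C@@H]3[C@H](c4ccc(O)c(OC)c4)OC[C@]23O)ccc1O | target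

**Summary**

Total steps: 12. Longest linear sequence: 11 steps (steps 1–3 and 5–12; step 4 is the side branch).

**Steps most likely to fail**

1. Step 9 (proposed new method). The cationic cascade may be diverted: ionisation of the allylic C3a–O bond of the product with aromatisation to a furan, closure of the vinyl cation on the ketone oxygen (carbonyl–alkyne metathesis), base-mediated enol silane formation with loss of the C4 configuration, or poor facial selectivity at C3a. The fallback uses known reactions, sets out from ketone 12 and returns at compound 15. SmI2/HMPA/t-BuOH in THF at −78 °C (ketyl–alkyne 5-exo-dig reductive cyclisation) should give (2R,3S)-2-[4-(benzyloxy)-3-methoxyphenyl]-4-{[4-(benzyloxy)-3-methoxyphenyl]methylidene}-3-{[(triethylsilyl)oxy]methyl}oxolan-3-ol F1. Hydroboration–oxidation (BH3·SMe2, then NaBO3), with boron at the benzylic carbon and hydrogen delivered to the ring carbon on the face of the tertiary OH, should give the benzylic alcohol F2. Dess–Martin oxidation should give the aryl ketone F3. HF·pyridine in THF removes the silyl group to the hydroxy ketone F4, which is not isolated and should close to the bicyclic lactol F5. Et3SiH/BF3·OEt2 in CH2Cl2 at −78 °C reduces the lactol through the cyclic aryl oxocarbenium ion with hydride on the convex face, which should give 15 with the endo aryl group.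

2. Step 11. The hydroxy enol ether may ionise and aromatise under the cationic iridium catalyst, or the tetrasubstituted alkene may be reduced too slowly. The fallback sets out from 14 and returns at 15 by ionic hydrogenation (Et3SiH, CF3CO2H, CH2Cl2, −40 °C). Protonation at C6a should give the cis-fused 1-aryl oxocarbenium ion (the trans-fused ion is too strained), and hydride then adds to C1 on the convex face, the known course for 1-aryl glycals. Further compound made: none F0.

3. Step 5. Branched-to-linear selectivity or enantioselectivity may be eroded with the propargylic alcohol as nucleophile, or the alkyne may bind the iridium. The fallback sets out from aldehyde 1 and alcohol 8 and returns at ether 9. Vinylmagnesium bromide (THF, 0 °C) adds to 1 to give racemic 1-[4-(benzyloxy)-3-methoxyphenyl]prop-2-en-1-ol F6. Lipase kinetic resolution (immobilised Candida antarctica lipase B, vinyl acetate, toluene) should leave (1S)-1-[4-(benzyloxy)-3-methoxyphenyl]prop-2-en-1-ol F7 and convert the other enantiomer into (1R)-1-[4-(benzyloxy)-3-methoxyphenyl]prop-2-en-1-yl acetate F8, which is separated. Appel bromination of 8 (CBr4, PPh3, CH2Cl2) gives 1-(benzyloxy)-4-(3-bromoprop-1-yn-1-yl)-2-methoxybenzene F9. Williamson etherification of F7 with F9 (NaH, DMF, 0 °C) gives 9 with retention at the carbinol carbon.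

**Further compounds**

F1 | step 9 | (2R,3S)-2-[4-(benzyloxy)-3-methoxyphenyl]-4-{[4-(benzyloxy)-3-methoxyphenyl]methylidene}-3-{[(triethylsilyl)oxy]methyl}oxolan-3-ol | COc1cc([C@H]2OCC(=Cc3ccc(OCc4ccccc4)c(OC)c3)[C@]2(O)CO[Si](CC)(CC)CC)ccc1OCc1ccccc1
F2 | step 9 | (2R,3S,4R)-2-[4-(benzyloxy)-3-methoxyphenyl]-4-{[4-(benzyloxy)-3-methoxyphenyl](hydroxy)methyl}-3-{[(triethylsilyl)oxy]methyl}oxolan-3-ol, both carbinol epimers | COc1cc([C@H]2OC[C@H](C(O)c3ccc(OCc4ccccc4)c(OC)c3)[C@]2(O)CO[Si](CC)(CC)CC)ccc1OCc1ccccc1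
F3 | step 9 | [4-(benzyloxy)-3-methoxyphenyl][(3S,4S,5R)-5-[4-(benzyloxy)-3-methoxyphenyl]-4-hydroxy-4-{[(triethylsilyl)oxy]methyl}oxolan-3-yl]methanone | COc1cc([C@H]2OC[C@H](C(=O)c3ccc(OCc4ccccc4)c(OC)c3)[C@]2(O)CO[Si](CC)(CC)CC)ccc1OCc1ccccc1
F4 | step 9 | [4-(benzyloxy)-3-methoxyphenyl][(3S,4S,5R)-5-[4-(benzyloxy)-3-methoxyphenyl]-4-hydroxy-4-(hydroxymethyl)oxolan-3-yl]methanone | COc1cc([C@H]2OC[C@H](C(=O)c3ccc(OCc4ccccc4)c(OC)c3)[C@]2(O)CO)ccc1OCc1ccccc1
F5 | step 9 | (3aS,4R,6aS)-1,4-bis[4-(benzyloxy)-3-methoxyphenyl]tetrahydro-1H,3H-furo[3,4-c]furan-1,3a(4H)-diol, both C1 epimers | COc1cc([C@H]2OC[C@@H]3C(O)(c4ccc(OCc5ccccc5)c(OC)c4)OC[C@]23O)ccc1OCc1ccccc1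
F0 | step 11 | none | none
F6 | step 5 | racemic 1-[4-(benzyloxy)-3-methoxyphenyl]prop-2-en-1-ol | COc1cc(C(O)C=C)ccc1OCc1ccccc1
F7 | step 5 | (1S)-1-[4-(benzyloxy)-3-methoxyphenyl]prop-2-en-1-ol | COc1cc([C@@H](O)C=C)ccc1OCc1ccccc1
F8 | step 5 | (1R)-1-[4-(benzyloxy)-3-methoxyphenyl]prop-2-en-1-yl acetate | COc1cc([C@H](OC(C)=O)C=C)ccc1OCc1ccccc1
F9 | step 5 | 1-(benzyloxy)-4-(3-bromoprop-1-yn-1-yl)-2-methoxybenzene | COc1cc(C#CCBr)ccc1OCc1ccccc1
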